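## The problem

Compound 17 is 5,7,8,2',3',4',5'-heptamethoxyflavone. Benzo ring A (C4a to C8a) is fused to pyranone ring C, and ring B is attached through the C2–C1' bond. There is no stereocentre, so nothing has to be set or relayed, and every selectivity question is one of position. Ring A must carry methoxy groups at C5, C7 and C8 with hydrogen at C6. The isomeric 5,6,7 pattern results whenever the other of the two ortho oxygens of a ring A ketone becomes O1. Ring B has four contiguous methoxy groups (C2' to C5') and a single hydrogen at C6', a pattern that is awkward to reach by substitution of a purchased arene. The pyranone ring is opened at C2 by hard nucleophiles and strong aqueous base, the 5-methoxy group peri to the carbonyl is the first ether to fall to Lewis acids, and both electron-rich arenes are easily oxidised. The enabling feature lies in ring B: the oxygens at C2' and C5' are para to each other, C6' carries hydrogen, and C1' carries the chromone. That is the pattern of the 4-methoxyphenol formed from a chromium alkenyl(methoxy)carbene, one CO ligand and a terminal alkyne, with the alkyne substituent next to the new hydroxyl.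

## Retrosynthesis

**17 to 16.** The O–CH3 bond at C2' is cut first. Of the seven ether oxygens this is the only one that no building block supplies as a methyl ether: in the ring construction below it comes from a CO ligand and appears as a free hydroxyl. Phenol 16 differs from 17 by one methyl group. The forward step only has to alkylate a hindered, unchelated phenol without touching the pyranone.

**16 to 9 and 14.** Ring B is cut at C5'–C6', C1'–C2' and C2'–C3'. This gives alkyne 9 (C1' and C6'), carbene complex 14 (C5', C4' and C3', each with its methoxy group) and one CO ligand of 14 (C2'). The neighbouring cuts, through C2–C1' or through ring C, all require a ready-made 2,3,4,5-tetraoxygenated aryl unit. This cut instead places the four oxygens and the lone C6'–H as the ring forms. Alkyne 9 holds rings A and C with a two-carbon handle; 14 is a three-carbon unit. The forward reaction must insert the alkyne with its substituted carbon next to the CO-derived carbon, must insert CO in preference to closing without it, and must leave the chromone alone. Its first product is the Cr(CO)3 complex 15, from which air should release 16.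

**14 to 10 and 11.** The bond between the carbene carbon and the alkenyl carbon and the O–CH3 bond of the carbene are cut. This is the classical route to alkoxycarbene complexes: vinyllithium 12 adds to a CO ligand of Cr(CO)6 (11), and the acylate 13 is O-methylated. Vinyllithium 12 comes from enol ether 10 by deprotonation. The E geometry of 10 puts lithium on the same side as the β-methoxy group, which coordinates it and rules out anti elimination of methoxide.

**9 to 8.** The terminal alkyne carbon is removed, leaving aldehyde 8 for a one-carbon homologation. Attaching an intact alkyne to C2 by cross-coupling would need a chromone with a leaving group at C2, a class that is not readily prepared. A C2 substituent at the aldehyde level, by contrast, falls out of the construction of ring C.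

**8 to 6, then to 4 and 5.** Ring C is cut at O1–C2 and C2–C3, through acetal 7 and diketone 6, back to acetophenone 4 and ester 5. Ester 5 brings C2 and the formyl carbon at the right oxidation level, masked as a diethyl acetal. An oxalate ester would bring that carbon as an ester, which would need reduction and reoxidation beside a reducible enone, two more steps. The forward sequence is a crossed Claisen condensation and an acid-catalysed cyclodehydration.

**4 to 2, then to 1.** The aryl–acetyl bond and one O–CH3 bond are cut, through tetramethoxy ketone 3. Direct ortho-acylation of phenol 1 would make its hydroxyl into O1. That oxygen is the isolated one of the four, so the chromone would come out as the 5,6,7 isomer. Phenol 1 is therefore capped first to the symmetrical ether 2, which has one kind of free position. After acylation to 3, the ortho methoxy group flanked by the acetyl group and a second methoxy group is cleaved to give 4. The forward reaction has to tell the two ortho methoxy groups of 3 apart.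

## Roads not taken

**Alternative 1:** Ring C is cut at O1–C8a, C4–C4a and O1–C2. The fragments are 3-(2,3,4,5-tetramethoxyphenyl)propiolic acid A2 and the aryne precursor 3,5-dimethoxy-2-(trimethylsilyl)phenyl triflate A3. In the forward step CsF releases the aryne from A3, and the carboxylate of A2 adds through oxygen at the aryne carbon remote from the methoxy group. The aryl anion then takes the acyl group, and the ortho-hydroxyaryl ynone closes by oxa-Michael addition to 5,7-dimethoxy-2-(2,3,4,5-tetramethoxyphenyl)chromen-4-one A1.
- Merits: one operation joins two fragments into the flavone core, no stoichiometric transition metal is used, and the methoxy group beside the aryne bond steers the insertion to the correct 5-methoxy arrangement.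
- Weak points: A1 lacks the C8 oxygen. It would have to be added by halogenation and copper-mediated methoxylation, with C8, C6 and the very electron-rich C6' of ring B all open to the electrophile. A2 also needs the tetraoxygenated aryl unit that is hard to buy.
- Comparison: this road reaches the flavone skeleton in fewer steps, is more convergent and avoids chromium. The chosen plan sets against this that all seven oxygens are in place once ring B has closed, so no late C–H oxygenation with three competing sites is needed.

**Alternative 2:** Ring A is cut at C5–C6. The precursor is racemic methyl 2-(1-methoxy-2-oxopropyl)-4-oxo-6-(2,3,4,5-tetramethoxyphenyl)-4H-pyran-3-carboxylate A5. With LiN(SiMe3)2 the methyl ketone enolate attacks the ester carbon, and loss of methanol and enolisation give 5,7-dihydroxy-8-methoxy-2-(2,3,4,5-tetramethoxyphenyl)chromen-4-one A4. Two O-methylations would finish the synthesis.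
- Merits: the C8 methoxy group is fixed in an open-chain precursor, so the 5,6,7 versus 5,7,8 question never arises. In this respect it is better than step 2 of the chosen plan.
- Weak points: A5 is a pyranone with three different substituents and would take many steps to assemble. Its most acidic proton is the methine between the pyranone, the methoxy group and the ketone, so the methyl enolate needed for closure must be formed as a dianion. The pyranone is exposed to amide base, and the chelated 5-hydroxyl needs forcing methylation.
- Comparison: ring A regiochemistry is more certain here. The chosen plan accepts one regioselective demethylation, with a fallback, in exchange for partners that are each made in one to five steps.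

**Alternative 3:** Ring A is cut at C4a–C5. The precursor is racemic 4-hydroxy-3-methoxy-4-[4-oxo-6-(2,3,4,5-tetramethoxyphenyl)-4H-pyran-2-yl]cyclobut-2-en-1-one A7. Heating opens the four-membered ring to a dienylketene, which closes by 6π electrocyclisation onto the pyranone carbon that becomes C4a. Tautomerisation gives 5,8-dihydroxy-7-methoxy-2-(2,3,4,5-tetramethoxyphenyl)chromen-4-one A6, and two O-methylations follow.
- Merits: the step is thermal, needs no reagent or metal, and places the oxygens at C5, C7 and C8 by construction. It uses the same dienylketene closure as the chosen key step without chromium.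
- Weak points: A7 requires addition of a pyranone metallated at C2 to one of the two ketones of a methoxycyclobutenedione, and such a nucleophile is not accessible while the C4 carbonyl is free. A6 is a para-hydroquinone that air converts to the quinone. Two methylations are needed, one at the chelated C5 hydroxyl, and the tetraoxygenated aryl unit is still required.
- Comparison: as a metal-free version of the same pericyclic logic it is cleaner in waste and atom economy. The chosen plan sets against this that both its partners come from ordinary condensation and lithiation chemistry, and that it builds ring B, the ring whose substitution is hardest to buy.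

Key step: step 7

Assumption: 10 is used as the pure E isomer, bought or fractionated from the commercial E/Z mixture. The alkene geometry is lost when its β-carbon becomes C3' of the arene, so it has no bearing on the structure of 16.

## Steps

Step 1
Reactants: 1 3,4,5-trimethoxyphenol
Product: 2 1,2,3,5-tetramethoxybenzene
Conditions: MeI, K2CO3, acetone, reflux
Reagents that add atoms: iodomethane, CI
Why: Williamson O-methylation of an unhindered phenol; it gives a symmetrical arene with one kind of free ring position.

Step 2
Reactants: 2 1,2,3,5-tetramethoxybenzene
Product: 4 1-(2-hydroxy-3,4,6-trimethoxyphenyl)ethanone, via 1-(2,3,4,6-tetramethoxyphenyl)ethanone 3 (not isolated)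
Conditions: AcCl, AlCl3 (2.5 equiv), CH2Cl2, 0 °C to rt; 1 M aq. HCl
Reagents that add atoms: acetyl chloride, CC(Cl)=O
Why: Friedel–Crafts acylation occurs at C4 of 2 (C4 and C6 are equivalent and activated by three methoxy groups). Excess AlCl3, chelated between the ketone oxygen and the ortho methoxy group of 3 that is flanked by a second methoxy group, should then cleave that ether by chloride attack on methyl; this is the known ortho-selective demethylation of aryl ketones, and the buttressed, out-of-plane methoxy group is the more basic and more strained of the two.

Step 3
Reactants: 4 1-(2-hydroxy-3,4,6-trimethoxyphenyl)ethanone; 5 ethyl diethoxyacetate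
Product: 6 4,4-diethoxy-1-(2-hydroxy-3,4,6-trimethoxyphenyl)butane-1,3-dione
Conditions: NaH (4 equiv), THF, reflux; then cold dilute aq. HCl
Reagents that add atoms: none
Why: Crossed Claisen condensation of the phenoxide–enolate dianion of the acetophenone with ester 5, the standard first stage of chromone syntheses; the acetal is inert to base, and 6 may sit partly as its enol or cyclic hemiketal, which converge in step 4.

Step 4
Reactants: 6 4,4-diethoxy-1-(2-hydroxy-3,4,6-trimethoxyphenyl)butane-1,3-dione
Product: 8 5,7,8-trimethoxy-4-oxo-4H-chromene-2-carbaldehyde, via 2-(diethoxymethyl)-5,7,8-trimethoxychromen-4-one 7 (not isolated)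
Conditions: conc. HCl (cat.), EtOH, reflux; then 3 M aq. HCl, 60 °C
Reagents that add atoms: water, O
Why: Acid-catalysed cyclodehydration of a 2-hydroxyaryl 1,3-diketone (phenol oxygen onto the distal ketone, loss of water) closes ring C to acetal 7. Aqueous acid then hydrolyses the diethyl acetal, and the aryl methyl ethers should survive dilute HCl.

Step 5
Reactants: 8 5,7,8-trimethoxy-4-oxo-4H-chromene-2-carbaldehyde
Product: 9 2-ethynyl-5,7,8-trimethoxychromen-4-one
Conditions: TMSCHN2 (1.2 equiv), n-BuLi (1.15 equiv), THF, −78 °C; add 8, −78 to 0 °C; aq. NH4Cl
Reagents that add atoms: trimethylsilyldiazomethane, C[Si](C)(C)C=[N+]=[N-]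
Why: Colvin rearrangement: lithiated trimethylsilyldiazomethane adds to the aldehyde, Peterson-type loss of Me3SiOLi gives a diazoalkene, and loss of N2 with a 1,2-hydrogen shift of the alkylidene carbene gives the terminal alkyne. The aldehyde is far more electrophilic than the vinylogous ester carbonyl, and the methanol-free, amine-free medium avoids conjugate addition to the pyranone.

Step 6
Reactants: 10 (E)-1,2-dimethoxyethene; 11 hexacarbonylchromium Cr(CO)6
Product: 14 pentacarbonyl[(E)-1,2-dimethoxyvinyl(methoxy)carbene]chromium, via (E)-1,2-dimethoxyvinyllithium 12 (not isolated), via lithium pentacarbonyl[(E)-2,3-dimethoxy-1-oxidoprop-2-enylidene]chromate 13 (not isolated)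
Conditions: t-BuLi (1.0 equiv), THF, −78 to −30 °C; Cr(CO)6, THF, −78 °C to rt; solvent exchange; Me3OBF4, CH2Cl2, 0 °C; argon throughout
Reagents that add atoms: trimethyloxonium tetrafluoroborate, C[O+](C)C.F[B-](F)(F)F
Why: Fischer synthesis of an alkoxycarbene complex of zerovalent chromium: α-deprotonation of the enol ether (lithium held by the cis β-methoxy group, so anti elimination of methoxide is closed), addition of the vinyllithium to a CO ligand, and O-methylation of the acylate by the oxonium salt. The alkene geometry is retained.

Step 7
Reactants: 9 2-ethynyl-5,7,8-trimethoxychromen-4-one; 14 pentacarbonyl[(E)-1,2-dimethoxyvinyl(methoxy)carbene]chromium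
Product: 16 2-(2-hydroxy-3,4,5-trimethoxyphenyl)-5,7,8-trimethoxychromen-4-one, via tricarbonyl[η6-2-(2-hydroxy-3,4,5-trimethoxyphenyl)-5,7,8-trimethoxychromen-4-one]chromium 15 (not isolated)
Conditions: 14 (1.5 equiv), THF (0.05 M), 50 °C, argon; then air, EtOAc, rt
Reagents that add atoms: none
Why: This is a Dötz benzannulation of an alkenyl(methoxy)carbene of zerovalent chromium with a terminal alkyne, the closest known reaction type. Thermal loss of one cis CO ligand from 14 opens a site for 9; the alkyne inserts into the Cr=C bond with its unsubstituted carbon joining the carbene carbon (C5'–C6'), giving an η3-vinylcarbene whose chromium-bound carbon carries the chromonyl group. CO insertion at that carbon (C1'–C2') gives an η4-dienylketene, and the ketene carbon bonds to the β-carbon of the former alkenyl group (C2'–C3') in a 6π electrocyclisation that closes the six-membered carbocycle. Tautomerisation of the cyclohexadienone, possible because the β-carbon carries hydrogen, gives the phenol as its Cr(CO)3 complex 15, and air oxidation of the metal releases 16. No stereocentre is formed. The step needs regioselective alkyne insertion and needs CO insertion to win over CO-free closure to five-membered rings: the first is secured by the terminal alkyne, whose hydrogen end alone fits beside the carbene substituents, the second by the combination of chromium, a methoxycarbene, an alkenyl in place of an aryl group and an ether solvent at moderate temperature. The conjugated C2=C3 bond of the chromone cannot enter a six-electron closure with the ketene and should remain a spectator.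

Step 8
Reactants: 16 2-(2-hydroxy-3,4,5-trimethoxyphenyl)-5,7,8-trimethoxychromen-4-one
Product: 17 5,7,8-trimethoxy-2-(2,3,4,5-tetramethoxyphenyl)chromen-4-one
Conditions: MeI, K2CO3, acetone, 50 °C
Reagents that add atoms: iodomethane, CI
Why: Williamson O-methylation of the 2'-phenol; carbonate in acetone is too weak a nucleophile to open the pyranone.

## Compound list

1 | 3,4,5-trimethoxyphenol | COc1cc(O)cc(OC)c1OC | starting material
2 | 1,2,3,5-tetramethoxybenzene | COc1cc(OC)c(OC)c(OC)c1 | intermediate
3 | 1-(2,3,4,6-tetramethoxyphenyl)ethanone | CC(=O)c1c(OC)cc(OC)c(OC)c1OC | intermediate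
4 | 1-(2-hydroxy-3,4,6-trimethoxyphenyl)ethanone | CC(=O)c1c(OC)cc(OC)c(OC)c1O | intermediate
5 | ethyl diethoxyacetate | CCOC(=O)C(OCC)OCC | starting material
6 | 4,4-diethoxy-1-(2-hydroxy-3,4,6-trimethoxyphenyl)butane-1,3-dione | CCOC(OCC)C(=O)CC(=O)c1c(OC)cc(OC)c(OC)c1O | intermediate
7 | 2-(diethoxymethyl)-5,7,8-trimethoxychromen-4-one | CCOC(OCC)c1cc(=O)c2c(OC)cc(OC)c(OC)c2o1 | intermediate
8 | 5,7,8-trimethoxy-4-oxo-4H-chromene-2-carbaldehyde | O=Cc1cc(=O)c2c(OC)cc(OC)c(OC)c2o1 | intermediate
9 | 2-ethynyl-5,7,8-trimethoxychromen-4-one | C#Cc1cc(=O)c2c(OC)cc(OC)c(OC)c2o1 | intermediate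
10 | (E)-1,2-dimethoxyethene | CO/C=C/OC | starting material
11 | hexacarbonylchromium Cr(CO)6 | [Cr].[C-]#[O+].[C-]#[O+].[C-]#[O+].[C-]#[O+].[C-]#[O+].[C-]#[O+] | starting material
12 | (E)-1,2-dimethoxyvinyllithium | CO/C=C(/OC)[Li] | intermediate
13 | lithium pentacarbonyl[(E)-2,3-dimethoxy-1-oxidoprop-2-enylidene]chromate | CO/C=C(/OC)C([O-])=[Cr].[C-]#[O+].[C-]#[O+].[C-]#[O+].[C-]#[O+].[C-]#[O+].[Li+] | intermediate
14 | pentacarbonyl[(E)-1,2-dimethoxyvinyl(methoxy)carbene]chromium | CO/C=C(/OC)C(OC)=[Cr].[C-]#[O+].[C-]#[O+].[C-]#[O+].[C-]#[O+].[C-]#[O+] | intermediate
15 | tricarbonyl[η6-2-(2-hydroxy-3,4,5-trimethoxyphenyl)-5,7,8-trimethoxychromen-4-one]chromium | COc1cc(-c2cc(=O)c3c(OC)cc(OC)c(OC)c3o2)c(O)c(OC)c1OC.[Cr].[C-]#[O+].[C-]#[O+].[C-]#[O+] | intermediate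
16 | 2-(2-hydroxy-3,4,5-trimethoxyphenyl)-5,7,8-trimethoxychromen-4-one | COc1cc(-c2cc(=O)c3c(OC)cc(OC)c(OC)c3o2)c(O)c(OC)c1OC | intermediate
17 | 5,7,8-trimethoxy-2-(2,3,4,5-tetramethoxyphenyl)chromen-4-one | COc1cc(-c2cc(=O)c3c(OC)cc(OC)c(OC)c3o2)c(OC)c(OC)c1OC | target

## Step count and least certain steps

Total: 8 steps. Longest linear sequence: 7 steps (1 to 2, 4, 6, 8, 9, 16, 17); the carbene branch (step 6) is one step and joins at step 7.

**Step 7 (key step).** The most likely failure is that CO insertion does not follow alkyne insertion. The β-methoxy group is a donor that stabilises the vinylcarbene, which can then close without CO to five-membered products. The electron-poor, conjugated alkyne may also oligomerise or take up nucleophiles at its terminus. Neither this trioxygenated carbene nor a chromonyl alkyne has a direct model. The fallback gives up the ring B construction and sets out from acetophenone 4. Rieche formylation of 1,2,3,4-tetramethoxybenzene (Cl2CHOMe, TiCl4) would give 2,3,4,5-tetramethoxybenzaldehyde F1. Claisen–Schmidt condensation of 4 with F1 (KOH, EtOH) would give (E)-1-(2-hydroxy-3,4,6-trimethoxyphenyl)-3-(2,3,4,5-tetramethoxyphenyl)prop-2-en-1-one F2. Oxidative cyclisation of F2 (catalytic I2, DMSO, 130 °C) would return to the route at 17.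

**Step 6.** Deprotonation of 10 may be incomplete, leaving tert-butyllithium that itself adds to Cr(CO)6, and the vinyllithium may lose LiOMe on warming. The electron-rich carbene may also be lost on chromatography. The fallback sets out from 10. The crude vinyllithium would be trapped with Me3SnCl as (Z)-(1,2-dimethoxyvinyl)trimethylstannane F3, which can be distilled free of tert-butyl by-products. Tin–lithium exchange of F3 with MeLi (THF, −78 °C) would regenerate 12 cleanly, and the route is rejoined at 12.

**Step 5.** Silanolate or excess diazo anion may add to the electrophilic pyranone or to the newly formed conjugated alkyne, and the diazo reagent may undergo cycloaddition to the enone. The fallback sets out from 8. Wittig reaction with the ylide from (bromomethyl)triphenylphosphonium bromide and KOtBu (THF, −78 °C) would give 2-[(Z)-2-bromoethenyl]-5,7,8-trimethoxychromen-4-one F4. Anti elimination of HBr from F4 with DBU (MeCN, rt) would return to the route at 9.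

**Step 2.** The Lewis acid may cleave the other ortho methoxy group of 3, the one next to hydrogen, which would lead to the 5,6,7 series, or it may remove more than one methyl group. The preference for the flanked ether rests on chelation and strain arguments. The fallback sets out from 1 and distinguishes the two ortho oxygens by O-alkylation. Ortho-acylation of 1 (AcOH, BF3·OEt2, 80 °C) would give 1-(2-hydroxy-4,5,6-trimethoxyphenyl)ethanone F5, with no regiochemical choice. The one remaining ortho methoxy group would be cleaved (AlCl3, MeCN) to 1-(2,6-dihydroxy-3,4-dimethoxyphenyl)ethanone F6. One equivalent of MeI with K2CO3 in acetone should then methylate the less hindered hydroxyl of F6, the one beside the ring hydrogen, and return to the route at 4.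

## Further compounds

F1 | step 7 | 2,3,4,5-tetramethoxybenzaldehyde | O=Cc1cc(OC)c(OC)c(OC)c1OC
F2 | step 7 | (E)-1-(2-hydroxy-3,4,6-trimethoxyphenyl)-3-(2,3,4,5-tetramethoxyphenyl)prop-2-en-1-one | COc1cc(/C=C/C(=O)c2c(OC)cc(OC)c(OC)c2O)c(OC)c(OC)c1OC
F3 | step 6 | (Z)-(1,2-dimethoxyvinyl)trimethylstannane | CO/C=C(/OC)[Sn](C)(C)C
F4 | step 5 | 2-[(Z)-2-bromoethenyl]-5,7,8-trimethoxychromen-4-one | Br/C=C\c1cc(=O)c2c(OC)cc(OC)c(OC)c2o1
F5 | step 2 | 1-(2-hydroxy-4,5,6-trimethoxyphenyl)ethanone | CC(=O)c1c(O)cc(OC)c(OC)c1OC
F6 | step 2 | 1-(2,6-dihydroxy-3,4-dimethoxyphenyl)ethanone | CC(=O)c1c(O)cc(OC)c(OC)c1O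
A1 | alternative 1 | 5,7-dimethoxy-2-(2,3,4,5-tetramethoxyphenyl)chromen-4-one | COc1cc(OC)c2c(c1)oc(-c1cc(OC)c(OC)c(OC)c1OC)cc2=O
A2 | alternative 1 | 3-(2,3,4,5-tetramethoxyphenyl)prop-2-ynoic acid | OC(=O)C#Cc1cc(OC)c(OC)c(OC)c1OC
A3 | alternative 1 | 3,5-dimethoxy-2-(trimethylsilyl)phenyl trifluoromethanesulfonate | COc1cc(OC)c([Si](C)(C)C)c(OS(=O)(=O)C(F)(F)F)c1
A4 | alternative 2 | 5,7-dihydroxy-8-methoxy-2-(2,3,4,5-tetramethoxyphenyl)chromen-4-one | COc1c(O)cc(O)c2c1oc(-c1cc(OC)c(OC)c(OC)c1OC)cc2=O
A5 | alternative 2 | methyl 2-(1-methoxy-2-oxopropyl)-4-oxo-6-(2,3,4,5-tetramethoxyphenyl)-4H-pyran-3-carboxylate (racemic) | COC(=O)c1c(C(OC)C(C)=O)oc(-c2cc(OC)c(OC)c(OC)c2OC)cc1=O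
A6 | alternative 3 | 5,8-dihydroxy-7-methoxy-2-(2,3,4,5-tetramethoxyphenyl)chromen-4-one | COc1cc(O)c2c(c1O)oc(-c1cc(OC)c(OC)c(OC)c1OC)cc2=O
A7 | alternative 3 | 4-hydroxy-3-methoxy-4-[4-oxo-6-(2,3,4,5-tetramethoxyphenyl)-4H-pyran-2-yl]cyclobut-2-en-1-one (racemic) | COC1=CC(=O)C1(O)c1cc(=O)cc(-c2cc(OC)c(OC)c(OC)c2OC)o1
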